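3 questions stand here, and your hunch answers the last by extending a line: more partner, proportionally more target.

| flask | starting material | partner | time |
|---|---|---|---|
| Sunday's | 0.120 M | 0.120 M |  |
| Monday's | 0.0480 M | 0.0480 M |  |
| Wednesday's | 0.0600 M | 0.120 M |  |
| Tuesday's | 0.120 M | 0.240 M |  |
| Friday's | 0.120 M | 0.420 M | 20 min |

| run | time / min | [target] / M |
|---|---|---|
| Sunday's run | 2.9 | 0.0139 |
| Sunday's run | 5.7 | 0.0275 |
| Sunday's run | 8.6 | 0.0337 |
| Sunday's run | 11 | 0.0366 |
| Sunday's run | 14 | 0.0404 |
| Sunday's run | 17 | 0.0420 |
| Sunday's run | 20 | 0.0440 |
| Monday's run | 2.9 | 0.0027 |
| Monday's run | 5.7 | 0.0068 |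
| Monday's run | 8.6 | 0.0090 |
| Monday's run | 11 | 0.0109 |
| Monday's run | 14 | 0.0134 |
| Monday's run | 17 | 0.0136 |
| Monday's run | 20 | 0.0144 |
| Wednesday's run | 2.9 | 0.0089 |
| Wednesday's run | 5.7 | 0.0194 |
| Wednesday's run | 8.6 | 0.0270 |
| Wednesday's run | 11 | 0.0317 |
| Wednesday's run | 14 | 0.0355 |
| Wednesday's run | 17 | 0.0369 |
| Wednesday's run | 20 | 0.0389 |
| Tuesday's run | 2.9 | 0.0269 |
| Tuesday's run | 5.7 | 0.0531 |
| Tuesday's run | 8.6 | 0.0691 |
| Tuesday's run | 11 | 0.0767 |
| Tuesday's run | 14 | 0.0824 |
| Tuesday's run | 17 | 0.0846 |
| Tuesday's run | 20 | 0.0853 |

(scatter of a reading: 4 × 10⁻⁴ M)

- order of the initial rate in [starting material], near the charge of the Sunday's run, the rate being that where two percent of its starting material are target (one fixed amount of target, the same in the runs compared)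
- order of the initial rate in [partner], near the charge of the Sunday's run, the rate being that where two percent of its starting material are target
- target in the Friday's run at 20 min, as a share of the starting material charged

- Overall: starting material + partner -> target.
- Constant volume, constant temperature.
- A reading of a species includes what of it is bound.
- "The second partner" is partner.
- An order is taken over about fifteen percent of the charge, up and down.

The orders come first, read from the first readings at one fixed time, which is cruder than the fixed amount of target asked for. At 2.9 min, Wednesday's flask, with half of Sunday's starting material, holds 0.640 of the target in Sunday's flask, which reads as an order of 0.643 in starting material. At the same time, Tuesday's flask, with twice Sunday's partner, holds 1.94 of the target in Sunday's flask, which reads as 0.953 in partner. Both are averages over a doubling, wider than the span asked.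

Your line does appear in the readings: at 20 min, Tuesday's flask holds twice the target of Sunday's, on the same starting material. So follow one partner molecule through those two flasks and ask its chance of standing as target at that time. The mean over the two flasks reads 0.361, and this is the partner yield, target at 20 min per partner charged.

Carried to Friday's flask, with 3.50 partners per starting material, the yield allows 126 % of the charge, more than the charge itself. The line therefore has to break in Friday's flask, where starting material is the limiting reagent by charge. The share should lie above Tuesday's 71.1 % and below 100 %, and this reckoning commits to the midpoint, 85.5 %.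

The forecast gives 0.5, 1 and 90 %, a higher share than this reckoning, and reads the stall thus: “This looks like a dying catalyst or active species”.

The flask gives 0.51, 0.71 and 78.3 %, a share inside the bracket and lower than the midpoint.

    starting material ⇌ intermediate + by-product (0.2112 /min, 0.8400 /M/min)
    intermediate + partner → target (2.736 /M/min)
    target → decomposed product (0.01542 /min)
    partner + by-product ⇌ reagent-by-product salt, settled at all times (189.0 /M)

In Friday's flask, the joining of partner and by-product to the salt makes no difference to the share at the asked time. Friday's flask holds 0.224 target per partner charged, less than the partner yield of 0.361.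

The runs are simulated from invented constants; noise was put on by code.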